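**Retrosynthetic overview**
1. Numbering: the cyclopentane ring is C1–C5 (C3 carbinol, C4 CMe2, C5 tertiary carbinol). The cycloheptanone ring is C1, C5–C10 (C8 CHMe, C9 quaternary, C10 C=O). The spacer is C11–C12 and the butenolide is C13(=C14H)–C15(=O)–O–C16H2.
2. Feature that makes the key step possible: the butenolide ring carries its only carbon substituent at C13. Its unsubstituted C15(=O)–O–C16H2 segment therefore maps onto C5–O1–C2 of 5-ethoxy-4-methyloxazole, and C13=C14 maps onto a terminal alkyne. The C11–C12 spacer keeps this event away from the core.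
3. Key disconnection: C14–C15 and C16–C13 are cut together. The forward reaction is an alkyne/oxazole Diels–Alder addition, loss of acetonitrile and hydrolysis of the 2-ethoxyfuran, run on the last heat-robust intermediate (octalone 18).
4. Core: C1–C5 (transannular aldol) leads back to a cyclodecane-5,10-dione, and this to a C5=C10 octalin (ozonolysis). That alkene is the ring-fusion bond of 6-methoxy-2-tetralone after Birch reduction. C9 is set by a chiral-imine Michael addition, C8 by hydrogenation, C3 by CBS reduction, and C5 and C1 in the aldol.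
5. Ring order: ring B (bought), ring A (arene, then Birch), butenolide (key step), ten-membered ring (ozonolysis), then the five- and seven-membered rings (aldol).

Key step: step 11

Remark: the facial sense of step 2 is assigned by analogy with the 2-methylcyclohexanone/(S)-amine case; (R)-1-phenylethylamine would serve in the same way if the sense were the opposite.

**Step 1**
Reactants: 1 6-methoxy-2-tetralone
Product: 4 (±)-6-methoxy-1-methyl-3,4-dihydronaphthalen-2(1H)-one, via pyrrolidine enamine 2 (not isolated), via iminium iodide 3 (not isolated)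
Conditions: pyrrolidine, toluene, reflux (−H2O); MeI, MeCN, reflux; H2O, AcOH, rt
Reagents that add atoms: iodomethane, CI; water, O; pyrrolidine, C1CCNC1 (kept only in 2 and 3)
Why: Stork enamine alkylation: the enamine forms only toward the benzylic carbon (the later C9), where it is conjugated with the arene, so methyl iodide should alkylate there once, and the racemic, enolisable centre that results is re-set in step 2.

**Step 2**
Reactants: 4 (±)-6-methoxy-1-methyl-2-tetralone; 5 (S)-1-phenylethylamine; 6 methyl acrylate
Product: 9 methyl 3-[(1S)-6-methoxy-1-methyl-2-oxo-1,2,3,4-tetrahydronaphthalen-1-yl]propanoate, via secondary enamine 7 (not isolated), via imine adduct 8 (not isolated)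
Conditions: 5, p-toluenesulfonic acid (cat.), toluene, reflux (−H2O); 6, THF, 60 °C; AcOH/H2O, rt
Reagents that add atoms: methyl acrylate (6), C=CC(=O)OC; water, O; (S)-1-phenylethylamine (5), C[C@H](N)c1ccccc1 (kept only in 7 and 8)
Why: Michael addition of a chiral imine through its secondary enamine tautomer (deracemising alkylation): the more substituted, arene-conjugated enamine 7 should add to methyl acrylate in a compact aza-ene-like transition state on the face turned away from the phenyl group of the auxiliary, which sets quaternary C9 in the spatial sense known for 2-methylcyclohexanone and the (S)-amine, and hydrolysis returns the amine.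

**Step 3**
Reactants: 9 keto ester
Product: 10 methyl 3-[(1R)-6-methoxy-1-methyl-2-methylidene-1,2,3,4-tetrahydronaphthalen-1-yl]propanoate
Conditions: Ph3PCH3Br, KOtBu, THF, 0 to 50 °C
Reagents that add atoms: methyltriphenylphosphonium bromide, C[P+](c1ccccc1)(c1ccccc1)c1ccccc1.[Br-]
Why: Wittig methylenation: the unstabilised ylide should take the ketone in preference to the ester, and the neighbouring C9 is quaternary and cannot epimerise (the descriptor changes only because the priorities change).

**Step 4**
Reactants: 10 methylidene ester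
Product: 11 methyl 3-[(1R,2R)-6-methoxy-1,2-dimethyl-1,2,3,4-tetrahydronaphthalen-1-yl]propanoate
Conditions: H2 (1 atm), Pd/C, EtOAc, rt
Reagents that add atoms: none
Why: Heterogeneous hydrogenation under steric approach control: peri strain with the aromatic C1–H and allylic strain with the methylidene group place the longer C9 chain pseudoaxial, so hydrogen should arrive on the opposite face and the new C8 methyl ends cis to the chain and trans to the C9 methyl.

**Step 5**
Reactants: 11 saturated ester
Product: 12 3-[(1R,2R)-6-methoxy-1,2-dimethyl-1,2,3,4-tetrahydronaphthalen-1-yl]propan-1-ol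
Conditions: LiAlH4, THF, 0 °C; then H2O
Reagents that add atoms: none
Why: Ester reduction with LiAlH4, which touches neither the anisole ring nor the two stereocentres.

**Step 6**
Reactants: 12 tetralin alcohol
Product: 13 3-[(1R,2R)-6-methoxy-1,2-dimethyl-1,2,3,4,5,8-hexahydronaphthalen-1-yl]propan-1-ol
Conditions: Li, NH3 (l), THF, t-BuOH, −78 to −33 °C; then H2O
Reagents that add atoms: none
Why: Birch reduction: the anisole ring should be protonated at C1 and C4, which leaves the enol ether C2=C3 and the tetrasubstituted C5=C10 alkene as in the estradiol methyl ether series, while the side-chain alkoxide is inert.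

**Step 7**
Reactants: 13 diene alcohol
Product: 14 3-[(1R,2R)-6-methoxy-1,2-dimethyl-1,2,3,4,5,8-hexahydronaphthalen-1-yl]propanal
Conditions: SO3·pyridine, DMSO, Et3N, CH2Cl2, 0 °C
Reagents that add atoms: none
Why: Parikh–Doering oxidation: the base-buffered activated-DMSO conditions should stop at the aldehyde and spare the acid-labile enol ether and the skipped diene.

**Step 8**
Reactants: 14 aldehyde
Product: 15 (1R,2R)-1-(but-3-yn-1-yl)-6-methoxy-1,2-dimethyl-1,2,3,4,5,8-hexahydronaphthalene
Conditions: dimethyl (1-diazo-2-oxopropyl)phosphonate, K2CO3, MeOH, 0 °C to rt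
Reagents that add atoms: dimethyl (1-diazo-2-oxopropyl)phosphonate, CC(=O)C(=[N+]=[N-])P(=O)(OC)OC
Why: Ohira–Bestmann variant of the Seyferth–Gilbert homologation: the diazophosphonate anion adds to the aldehyde, and loss of phosphate and nitrogen gives the terminal alkyne C13≡C14 in basic methanol, which the enol ether tolerates but the later β,γ-enone would not.

**Step 9**
Reactants: 15 alkynyl enol ether
Product: 16 (5R,6R)-5-(but-3-yn-1-yl)-5,6-dimethyl-3,4,5,6,7,8-hexahydronaphthalen-2(1H)-one
Conditions: oxalic acid, THF/H2O, rt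
Reagents that add atoms: water, O
Why: Enol ether hydrolysis under the mild oxalic acid conditions of the 19-norsteroid series, which should give the β,γ-unsaturated ketone without moving C5=C10 into conjugation.

**Step 10**
Reactants: 16 β,γ-enone
Product: 18 (5R,6R)-5-(but-3-yn-1-yl)-1,1,5,6-tetramethyl-3,4,5,6,7,8-hexahydronaphthalen-2(1H)-one, via monomethyl ketone 17 (not isolated)
Conditions: KOtBu (2.2 equiv) added to 16 and MeI (6 equiv), THF/t-BuOH, 0 °C
Reagents that add atoms: iodomethane, CI
Why: Deconjugative α,α-dialkylation of an extended enolate: C4–H is activated by both C3=O and C5=C10, the 3,5(10)-dienolate is alkylated twice at its α-carbon C4 so that C5=C10 stays in place, the centre made in 17 is erased in 18, and tert-butoxide is too weak a base to metalate the alkyne.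

**Step 11**
Reactants: 18 alkynyl octalone; 19 5-ethoxy-4-methyl-1,3-oxazole
Product: 22 4-{2-[(1R,2R)-1,2,5,5-tetramethyl-6-oxo-1,2,3,4,5,6,7,8-octahydronaphthalen-1-yl]ethyl}furan-2(5H)-one, via bicyclic cycloadduct 20 (not isolated), via 2-ethoxyfuran 21 (not isolated)
Conditions: 19 (5 equiv), 2,6-di-tert-butyl-4-methylphenol (cat.), 1,2-dichlorobenzene, sealed tube, 180 °C; then 1 M HCl, THF, rt (same flask)
Reagents that add atoms: 5-ethoxy-4-methyl-1,3-oxazole (19), CCOc1ocnc1C; water, O
Why: The azadiene C2=N3–C4=C5 of 19 should add across C13≡C14 in a concerted suprafacial [4+2] cycloaddition that makes C16–C13 and C15–C14 in the same event (20), cycloreversion then expels N3≡C4–CH3 as acetonitrile and leaves 2-ethoxyfuran 21, and dilute acid protonates C16, adds water at C15 and releases ethanol to give the conjugated butenolide at its final oxidation level. The closest known reaction type is the oxazole–alkyne Diels–Alder/retro-Diels–Alder furan synthesis, which is established between separate molecules for oxazoles and unactivated silyl- or stannylalkynes at about 180–250 °C and within one molecule for 5-alkoxyoxazoles and unactivated alkynes, where the alkoxyfurans are hydrolysed to butenolides. The oxygen-bridged six-membered ring of 20 closes by cycloaddition, both bonds at once, and the five-membered ring C13–C14–C15–O–C16 is what is left of it after the cycloreversion, so no separate ring-closing event is needed. The only new stereocentres are the two bridgeheads of 20, which vanish with the loss of acetonitrile, and C8 and C9 are spectators. The step needs regioselectivity, chain-bearing C13 to oxazole C2 and C14–H to oxazole C5, and this is secured sterically (C2 carries only hydrogen, C5 carries the ethoxy group and is flanked by the C4 methyl) and electronically (the largest HOMO coefficient of a 1-alkoxy diene lies at the far terminus C2, the larger LUMO coefficient of an alkyl alkyne at its substituted carbon). It also needs chemoselectivity and heat tolerance, which 18 secures because C5=C10 is tetrasubstituted and walled in by quaternary C4 and C9, the quaternary C4 forbids conjugation of the β,γ-enone under heat or acid, and the heat- and base-labile ketol does not yet exist.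

**Step 12**
Reactants: 22 butenolide ketone
Product: 23 4-{2-[(1R,2R,6S)-6-hydroxy-1,2,5,5-tetramethyl-1,2,3,4,5,6,7,8-octahydronaphthalen-1-yl]ethyl}furan-2(5H)-one
Conditions: (R)-2-methyl-CBS-oxazaborolidine [(3aR)-1-methyl-3,3-diphenyltetrahydro-1H,3H-pyrrolo[1,2-c][1,3,2]oxazaborole] (0.2 equiv), BH3·SMe2, THF, −20 °C; then MeOH
Reagents that add atoms: none
Why: Corey–Bakshi–Shibata reduction: the catalyst tells quaternary C4 (large) from C2H2 (small), so the (R)-catalyst should give the (3S)-carbinol under reagent control, while the hindered alkene and, at low temperature, the butenolide are left alone.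

**Step 13**
Reactants: 23 hydroxy octalin
Product: 24 4-{2-[(1R,2R,7S)-7-hydroxy-1,2,6,6-tetramethyl-5,10-dioxocyclodecyl]ethyl}furan-2(5H)-one
Conditions: O3, CH2Cl2/MeOH, −78 °C; then Me2S, −78 °C to rt
Reagents that add atoms: ozone, [O-][O+]=O
Why: Ozonolysis with reductive work-up: the electron-rich tetrasubstituted C5=C10 alkene should be consumed well before the electron-poor butenolide alkene, so the former ring-fusion bond is cut and rings A and B merge into the ten-membered 5,10-diketone with C3, C8 and C9 untouched.

**Step 14**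
Reactants: 24 hydroxy diketone
Product: 27 4-{2-[(2S,3aS,5R,6R,8aS)-2,8a-dihydroxy-1,1,5,6-tetramethyl-4-oxodecahydroazulen-5-yl]ethyl}furan-2(5H)-one (target), via bridged enol ether 25 (not isolated), via cis-fused ketol 26 (not isolated)
Conditions: camphor-10-sulfonic acid (0.1 equiv), water-saturated CH2Cl2, 0 °C to rt
Reagents that add atoms: water, O (lost on the way to 25 and taken up again)
Why: Acid-catalysed transannular aldol of a cyclodecane-1,6-dione (the classical octalin-to-hydroazulene remodelling): only C10=O lies within five-ring reach of the C3 hydroxyl, so it is drawn into enol ether 25 and becomes the donor at C1 while C5=O stays the acceptor; the C3–O–C10 bridge forces C1–C10 and C5–C6 onto the face of the C3 oxygen, which fixes C5 (hydroxyl trans to the C3 hydroxyl) in cis-ketol 26; acid-catalysed enolisation should then epimerise C1 to the less crowded trans-fused ketol, whose C5 hydroxyl can hydrogen-bond to C10=O.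

**Compound list**
1 | 6-methoxy-3,4-dihydronaphthalen-2(1H)-one (6-methoxy-2-tetralone) | COc1ccc2c(c1)CCC(=O)C2 | starting material
2 | 1-(6-methoxy-3,4-dihydronaphthalen-2-yl)pyrrolidine | COc1ccc2c(c1)CCC(=C2)N1CCCC1 | intermediate
3 | 1-(6-methoxy-1-methyl-3,4-dihydronaphthalen-2(1H)-ylidene)pyrrolidinium iodide (racemic) | COc1ccc2c(c1)CCC(=[N+]1CCCC1)C2C.[I-] | intermediate
4 | (±)-6-methoxy-1-methyl-3,4-dihydronaphthalen-2(1H)-one | COc1ccc2c(c1)CCC(=O)C2C | intermediate
5 | (S)-1-phenylethylamine | C[C@H](N)c1ccccc1 | starting material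
6 | methyl acrylate | C=CC(=O)OC | starting material
7 | 6-methoxy-1-methyl-N-[(1S)-1-phenylethyl]-3,4-dihydronaphthalen-2-amine | C[C@H](NC1=C(C)c2ccc(OC)cc2CC1)c1ccccc1 | intermediate
8 | methyl 3-[(1S)-6-methoxy-1-methyl-2-{[(1S)-1-phenylethyl]imino}-1,2,3,4-tetrahydronaphthalen-1-yl]propanoate | C[C@H](N=C1CCc2cc(OC)ccc2[C@]1(C)CCC(=O)OC)c1ccccc1 | intermediate
9 | methyl 3-[(1S)-6-methoxy-1-methyl-2-oxo-1,2,3,4-tetrahydronaphthalen-1-yl]propanoate | O=C1CCc2cc(OC)ccc2[C@]1(C)CCC(=O)OC | intermediate
10 | methyl 3-[(1R)-6-methoxy-1-methyl-2-methylidene-1,2,3,4-tetrahydronaphthalen-1-yl]propanoate | C=C1CCc2cc(OC)ccc2[C@]1(C)CCC(=O)OC | intermediate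
11 | methyl 3-[(1R,2R)-6-methoxy-1,2-dimethyl-1,2,3,4-tetrahydronaphthalen-1-yl]propanoate | C[C@@H]1CCc2cc(OC)ccc2[C@]1(C)CCC(=O)OC | intermediate
12 | 3-[(1R,2R)-6-methoxy-1,2-dimethyl-1,2,3,4-tetrahydronaphthalen-1-yl]propan-1-ol | C[C@@H]1CCc2cc(OC)ccc2[C@]1(C)CCCO | intermediate
13 | 3-[(1R,2R)-6-methoxy-1,2-dimethyl-1,2,3,4,5,8-hexahydronaphthalen-1-yl]propan-1-ol | C[C@@H]1CCC2=C(CC=C(OC)C2)[C@]1(C)CCCO | intermediate
14 | 3-[(1R,2R)-6-methoxy-1,2-dimethyl-1,2,3,4,5,8-hexahydronaphthalen-1-yl]propanal | C[C@@H]1CCC2=C(CC=C(OC)C2)[C@]1(C)CCC=O | intermediate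
15 | (1R,2R)-1-(but-3-yn-1-yl)-6-methoxy-1,2-dimethyl-1,2,3,4,5,8-hexahydronaphthalene | C[C@@H]1CCC2=C(CC=C(OC)C2)[C@]1(C)CCC#C | intermediate
16 | (5R,6R)-5-(but-3-yn-1-yl)-5,6-dimethyl-3,4,5,6,7,8-hexahydronaphthalen-2(1H)-one | C[C@@H]1CCC2=C(CCC(=O)C2)[C@]1(C)CCC#C | intermediate
17 | (5R,6R)-5-(but-3-yn-1-yl)-1,5,6-trimethyl-3,4,5,6,7,8-hexahydronaphthalen-2(1H)-one (both C1 epimers) | C[C@@H]1CCC2=C(CCC(=O)C2C)[C@]1(C)CCC#C | intermediate
18 | (5R,6R)-5-(but-3-yn-1-yl)-1,1,5,6-tetramethyl-3,4,5,6,7,8-hexahydronaphthalen-2(1H)-one | C[C@@H]1CCC2=C(CCC(=O)C2(C)C)[C@]1(C)CCC#C | intermediate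
19 | 5-ethoxy-4-methyl-1,3-oxazole | CCOc1ocnc1C | starting material
20 | 4-ethoxy-3-methyl-7-oxa-2-azabicyclo[2.2.1]hepta-2,5-diene bearing at C6 the 2-[(1R,2R)-1,2,5,5-tetramethyl-6-oxo-octahydronaphthalen-1-yl]ethyl group (both bridgehead epimers) | C[C@@H]1CCC2=C(CCC(=O)C2(C)C)[C@]1(C)CCC1=CC2(OCC)OC1N=C2C | intermediate
21 | (5R,6R)-5-[2-(5-ethoxyfuran-3-yl)ethyl]-1,1,5,6-tetramethyl-3,4,5,6,7,8-hexahydronaphthalen-2(1H)-one | C[C@@H]1CCC2=C(CCC(=O)C2(C)C)[C@]1(C)CCc1coc(OCC)c1 | intermediate
22 | 4-{2-[(1R,2R)-1,2,5,5-tetramethyl-6-oxo-1,2,3,4,5,6,7,8-octahydronaphthalen-1-yl]ethyl}furan-2(5H)-one | C[C@@H]1CCC2=C(CCC(=O)C2(C)C)[C@]1(C)CCC1=CC(=O)OC1 | intermediate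
23 | 4-{2-[(1R,2R,6S)-6-hydroxy-1,2,5,5-tetramethyl-1,2,3,4,5,6,7,8-octahydronaphthalen-1-yl]ethyl}furan-2(5H)-one | C[C@@H]1CCC2=C(CC[C@H](O)C2(C)C)[C@]1(C)CCC1=CC(=O)OC1 | intermediate
24 | 4-{2-[(1R,2R,7S)-7-hydroxy-1,2,6,6-tetramethyl-5,10-dioxocyclodecyl]ethyl}furan-2(5H)-one | C[C@@H]1CCC(=O)C(C)(C)[C@@H](O)CCC(=O)[C@]1(C)CCC1=CC(=O)OC1 | intermediate
25 | bridged 2,3-dihydrofuran from 24 (O joins C3 and C10, enol ether C1=C10, ketone at C5; C3, C8, C9 as in 24) | C[C@@H]1CCC(=O)C(C)(C)[C@@H]2CC=C(O2)[C@]1(C)CCC1=CC(=O)OC1 | intermediate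
26 | 4-{2-[(2S,3aR,5R,6R,8aS)-2,8a-dihydroxy-1,1,5,6-tetramethyl-4-oxodecahydroazulen-5-yl]ethyl}furan-2(5H)-one (cis-fused C1 epimer) | C[C@@H]1CC[C@]2(O)[C@@H](C[C@H](O)C2(C)C)C(=O)[C@]1(C)CCC1=CC(=O)OC1 | intermediate
27 | 4-{2-[(2S,3aS,5R,6R,8aS)-2,8a-dihydroxy-1,1,5,6-tetramethyl-4-oxodecahydroazulen-5-yl]ethyl}furan-2(5H)-one | C[C@@H]1CC[C@]2(O)[C@H](C[C@H](O)C2(C)C)C(=O)[C@]1(C)CCC1=CC(=O)OC1 | target

**Step count and risks**
Total steps: 14. Longest linear sequence: 14 (from 1).

The three steps most likely to fail are steps 11, 14 and 13.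

**Step 11.** Cycloaddition of an electron-rich azadiene to an unactivated alkyne may be too slow. Thermal decay of the oxazole or of the ethoxyfuran could then overtake it, and regiocontrol may erode.
- The fallback sets out from 18 and makes the same two carbon–carbon bonds by a ketene [2+2] cycloaddition.
- Dichloroketene (Cl3CCOCl, zinc–copper couple Zn–Cu, Et2O/DME) should add with its carbonyl carbon to C14 and its CCl2 carbon to C13. This gives the 4,4-dichlorocyclobutenone F1.
- Zn, AcOH and TMEDA remove both chlorines to give the 3-substituted cyclobutenone F2.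
- Baeyer–Villiger oxidation (H2O2, AcOH, 0 °C) of the strained ketone, which reacts far faster than the hindered C3 ketone, inserts oxygen next to the CH2 group.
- Either sense of migration would end, after double-bond shift, at the same 4-substituted furan-2(5H)-one. The fallback comes back to the route at 22.

**Step 14.** Three things may go wrong. The closure may run in the opposite direction (C6 onto C10). The ketol may lose water to give the C1=C5 enone. The C1 equilibrium may not favour the trans-fused form.
- The fallback sets out from 24 and gives up the hydroxyl template in favour of a base-equilibrated aldol.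
- TBSOTf and 2,6-lutidine cap the C3 hydroxyl to give the silyl ether F3. This also blocks retro-aldol cleavage of C3–C4.
- DBU in toluene at rt closes C1–C5 reversibly, so the ring fusion is formed directly under thermodynamic control. The product is the silylated ketol F4.
- HF·pyridine in THF frees the C3 hydroxyl, and the fallback comes back to the route at 27.

**Step 13.** Attack of ozone on an alkene walled in by two quaternary carbons may stop at oxygen-atom transfer, or it may become slower than attack on the butenolide.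
- The fallback sets out from 23.
- m-CPBA with NaHCO3 in CH2Cl2 gives the 5,10-epoxide F5 (either face serves).
- H5IO6 in THF/H2O opens it to the glycol and cleaves the glycol in the same flask. The fallback comes back to the route at 24.

**Further compounds**
F1 | step 11 | (5R,6R)-5-[2-(4,4-dichloro-3-oxocyclobut-1-en-1-yl)ethyl]-1,1,5,6-tetramethyl-3,4,5,6,7,8-hexahydronaphthalen-2(1H)-one | C[C@@H]1CCC2=C(CCC(=O)C2(C)C)[C@]1(C)CCC1=CC(=O)C1(Cl)Cl
F2 | step 11 | (5R,6R)-1,1,5,6-tetramethyl-5-[2-(3-oxocyclobut-1-en-1-yl)ethyl]-3,4,5,6,7,8-hexahydronaphthalen-2(1H)-one | C[C@@H]1CCC2=C(CCC(=O)C2(C)C)[C@]1(C)CCC1=CC(=O)C1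
F3 | step 14 | C3 tert-butyldimethylsilyl ether of 24 | C[C@@H]1CCC(=O)C(C)(C)[C@@H](O[Si](C)(C)C(C)(C)C)CCC(=O)[C@]1(C)CCC1=CC(=O)OC1
F4 | step 14 | C3 tert-butyldimethylsilyl ether of 27 | C[C@@H]1CC[C@]2(O)[C@H](C[C@H](O[Si](C)(C)C(C)(C)C)C2(C)C)C(=O)[C@]1(C)CCC1=CC(=O)OC1
F5 | step 13 | 5,10-epoxide of 23 (epoxide face not defined) | C[C@@H]1CCC23OC3(CC[C@H](O)C2(C)C)[C@]1(C)CCC1=CC(=O)OC1
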